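## Retrosynthetic overview
1. Target 13 ⇐ macrolide 12 by a Schenck ene reaction (¹O₂) on the single C7=C8 alkene (last step, no ring formed).
2. 12 ⇐ acyclic 10 by C3–C4 reductive aldehyde–ketone coupling (14-membered ring, formed second) and translactonisation onto the thioester (δ-lactone, formed third).
3. 10 ⇐ enal 7 + ketene thioacetal 9 by iminium-catalysed Mukaiyama–Michael addition (C1–C15 bond); 7 ⇐ epoxy aldehyde 5 by Wittig reaction.
4. 5 ⇐ keto-aldehyde 4 by a new aldehyde-tethered, amine-catalysed asymmetric epoxidation (oxirane formed first; first lasting stereocentres); 4 ⇐ (E,E)-farnesylacetone 1 by terminal C=C cleavage.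
5. Locants are cembrane numbers: C1 = ring CH carrying the C15(Me)–C16 branch, C3/C4 = O-bearing carbons, C7=C8, C11/C12 = epoxide.

Assumption: (5E,9E)-farnesylacetone is bought as the single geometric isomer; catalyst-bound species of catalytic cycles are described in the Why lines and not numbered.

## Route

Step 1
Reactants: 1 (5E,9E)-6,10,14-trimethylpentadeca-5,9,13-trien-2-one
Product: 3 (5E,9E)-12-(3,3-dimethyloxiran-2-yl)-6,10-dimethyldodeca-5,9-dien-2-one (racemic), via bromohydrin 2 (not isolated)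
Conditions: NBS (1.05 equiv), THF/H2O, 0 °C; then K2CO3, MeOH, rt
Reagents that add atoms: water, O (epoxide oxygen); N-bromosuccinimide, O=C1CCC(=O)N1Br (Br in 2 only)
Why: van Tamelen-type bromohydrin formation is selective for the terminal trisubstituted alkene and base closes the epoxide (Williamson); the transient racemic centre is erased in step 2.

Step 2
Reactants: 3 (5E,9E)-12-(3,3-dimethyloxiran-2-yl)-6,10-dimethyldodeca-5,9-dien-2-one
Product: 4 (4E,8E)-4,8-dimethyl-12-oxotrideca-4,8-dienal
Conditions: H5IO6 (1.2 equiv), THF/Et2O, 0 °C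
Reagents that add atoms: none
Why: Periodic acid hydrolyses the terminal epoxide and cleaves the glycol (Malaprade cleavage) without touching the ketone or the internal alkenes.

Step 3
Reactants: 4 (4E,8E)-4,8-dimethyl-12-oxotrideca-4,8-dienal
Product: 5 3-[(2S,3S)-2-methyl-3-[(3E)-3-methyl-7-oxooct-3-en-1-yl]oxiran-2-yl]propanal
Conditions: the appropriate enantiomer of trans-2,5-diphenylpyrrolidine·TfOH (20 mol%), Oxone (1.5 equiv KHSO5), MeCN/aq. phosphate buffer pH 7.5, 15 mM, 0 °C
Reagents that add atoms: potassium peroxymonosulfate (Oxone), [K+].[O-]S(=O)(=O)OO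
Why: Proposed new method: the hindered C2-symmetric amine condenses only with the aldehyde (not the methyl ketone), HSO5⁻ turns the iminium into an oxaziridinium, and its electrophilic oxygen can reach only the γ,δ-alkene C11=C12 through a five/six-membered spiro transition state (attack at O anti to the O–N bond fits a two-carbon tether, and high dilution suppresses intermolecular transfer to C7=C8); the phenyl groups fix the face of peroxide addition and so the (11S,12S) epoxide, and hydrolysis releases the amine for turnover; the closest known reactions are Oxone epoxidation catalysed by iminium salts formed in situ from chiral amines and aldehydes, and stoichiometric intramolecular oxygen transfer in unsaturated oxaziridinium salts.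

Step 4
Reactants: 5 3-[(2S,3S)-2-methyl-3-[(3E)-3-methyl-7-oxooct-3-en-1-yl]oxiran-2-yl]propanal; 6 (triphenyl-λ5-phosphanylidene)acetaldehyde
Product: 7 (2E)-5-[(2S,3S)-2-methyl-3-[(3E)-3-methyl-7-oxooct-3-en-1-yl]oxiran-2-yl]pent-2-enal
Conditions: Ph3P=CHCHO (1.1 equiv), toluene, 60 °C
Reagents that add atoms: 6 (triphenyl-λ5-phosphanylidene)acetaldehyde, O=CC=P(c1ccccc1)(c1ccccc1)c1ccccc1
Why: Wittig olefination with a stabilised ylide is E-selective and takes the aldehyde in preference to the methyl ketone, and the neutral conditions spare the epoxide.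

Step 5
Reactants: 8 S-ethyl propanethioate
Product: 9 {[(1Z)-1-(ethylsulfanyl)prop-1-en-1-yl]oxy}(trimethyl)silane
Conditions: LDA, THF, −78 °C; TMSCl; distil
Reagents that add atoms: chlorotrimethylsilane, C[Si](C)(C)Cl
Why: Kinetic deprotonation of the thioester and O-silylation give the silyl ketene thioacetal (methyl cis to sulfur).

Step 6
Reactants: 7 (2E)-5-[(2S,3S)-2-methyl-3-[(3E)-3-methyl-7-oxooct-3-en-1-yl]oxiran-2-yl]pent-2-enal; 9 {[(1Z)-1-(ethylsulfanyl)prop-1-en-1-yl]oxy}(trimethyl)silane
Product: 10 S-ethyl (2S,3R)-2-methyl-5-[(2S,3S)-2-methyl-3-[(3E)-3-methyl-7-oxooct-3-en-1-yl]oxiran-2-yl]-3-(2-oxoethyl)pentanethioate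
Conditions: (2S,5S)-5-benzyl-2-tert-butyl-3-methylimidazolidin-4-one·2,4-dinitrobenzoic acid (20 mol%), CH2Cl2/i-PrOH, H2O (2 equiv), −60 °C
Reagents that add atoms: 9 {[(1Z)-1-(ethylsulfanyl)prop-1-en-1-yl]oxy}(trimethyl)silane, C/C=C(\SCC)O[Si](C)(C)C
Why: Iminium-catalysed Mukaiyama–Michael addition: the benzyl group shields one face of the E-iminium so the nucleophile adds to C1 from the open face (1R, same sense as established additions to crotonaldehyde), and the C15 methyl centre (expected mainly syn, not verified) is re-equilibrated in step 7.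

Step 7
Reactants: 10 S-ethyl (2S,3R)-2-methyl-5-[(2S,3S)-2-methyl-3-[(3E)-3-methyl-7-oxooct-3-en-1-yl]oxiran-2-yl]-3-(2-oxoethyl)pentanethioate
Product: 12 (1R,3R,4S,7E,11S,12S,15S)-11,12-epoxy-4-hydroxycembr-7-en-16,3-olide, via diol thioester 11 (not isolated)
Conditions: SmI2 (3 equiv), HMPA, THF, 0 °C, syringe-pump addition (final 2 mM); then crude + DBU (1 equiv), PhMe, 60 °C
Reagents that add atoms: none
Why: SmI2 aldehyde–ketone pinacol macrocyclisation forms C3–C4, with the erythro (3R,4S) pair expected from an HMPA-solvated open transition state (antiperiplanar oxygens, extended C2–C5 backbone) and the 1,3-relation to C1 from a chair-like pre-lactone array; DBU then drives translactonisation by 3-OH onto the thioester and equilibrates C15 to the equatorial 15S methyl.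

Step 8
Reactants: 12 (1R,3R,4S,7E,11S,12S,15S)-11,12-epoxy-4-hydroxycembr-7-en-16,3-olide
Product: 13 (1R,3R,4S,7R,11S,12S,15S)-11,12-epoxy-7-hydroperoxy-4-hydroxycembr-8(19)-en-16,3-olide
Conditions: O2, TPP (1 mol%), visible light, CH2Cl2, −20 °C
Reagents that add atoms: dioxygen, O=O
Why: Schenck ene reaction: ¹O₂ adds to the exposed peripheral face of the only alkene, bonding at C7 and abstracting H from the C19 methyl on the more crowded side (cis effect), which gives the 7R hydroperoxide and the 8(19)-methylene; the 8-OOH/Δ6 regioisomer is the expected by-product.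

## Compound list
1 | (5E,9E)-6,10,14-trimethylpentadeca-5,9,13-trien-2-one ((E,E)-farnesylacetone) | CC(=O)CC/C=C(\C)CC/C=C(\C)CCC=C(C)C | starting material
2 | (5E,9E)-13-bromo-14-hydroxy-6,10,14-trimethylpentadeca-5,9-dien-2-one (racemic) | CC(=O)CC/C=C(\C)CC/C=C(\C)CCC(Br)C(C)(C)O | intermediate
3 | (5E,9E)-12-(3,3-dimethyloxiran-2-yl)-6,10-dimethyldodeca-5,9-dien-2-one (racemic) | CC(=O)CC/C=C(\C)CC/C=C(\C)CCC1OC1(C)C | intermediate
4 | (4E,8E)-4,8-dimethyl-12-oxotrideca-4,8-dienal | CC(=O)CC/C=C(\C)CC/C=C(\C)CCC=O | intermediate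
5 | 3-[(2S,3S)-2-methyl-3-[(3E)-3-methyl-7-oxooct-3-en-1-yl]oxiran-2-yl]propanal | CC(=O)CC/C=C(\C)CC[C@@H]1O[C@@]1(C)CCC=O | intermediate
6 | (triphenyl-λ5-phosphanylidene)acetaldehyde | O=CC=P(c1ccccc1)(c1ccccc1)c1ccccc1 | starting material
7 | (2E)-5-[(2S,3S)-2-methyl-3-[(3E)-3-methyl-7-oxooct-3-en-1-yl]oxiran-2-yl]pent-2-enal | CC(=O)CC/C=C(\C)CC[C@@H]1O[C@@]1(C)CC/C=C/C=O | intermediate
8 | S-ethyl propanethioate | CCC(=O)SCC | starting material
9 | {[(1Z)-1-(ethylsulfanyl)prop-1-en-1-yl]oxy}(trimethyl)silane | C/C=C(\SCC)O[Si](C)(C)C | intermediate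
10 | S-ethyl (2S,3R)-2-methyl-5-[(2S,3S)-2-methyl-3-[(3E)-3-methyl-7-oxooct-3-en-1-yl]oxiran-2-yl]-3-(2-oxoethyl)pentanethioate | CC(=O)CC/C=C(\C)CC[C@@H]1O[C@@]1(C)CC[C@H](CC=O)[C@H](C)C(=O)SCC | intermediate
11 | S-ethyl (2S)-2-[(1R,3R,4S,7E,11S,12S)-11,12-epoxy-3,4-dihydroxy-4,8,12-trimethylcyclotetradec-7-en-1-yl]propanethioate (cembrane numbering) | C/C1=C\CC[C@](C)(O)[C@H](O)C[C@@H](CC[C@]2(C)O[C@H]2CC1)[C@H](C)C(=O)SCC | intermediate
12 | (1R,3R,4S,7E,11S,12S,15S)-11,12-epoxy-4-hydroxycembr-7-en-16,3-olide (14-membered ring; C16→O3 δ-lactone with 15-Me; 4-OH/4-Me; 7E alkene; 11,12-epoxide) | C/C1=C\CC[C@](C)(O)[C@H]2C[C@@H](CC[C@]3(C)O[C@H]3CC1)[C@H](C)C(=O)O2 | intermediate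
13 | (1R,3R,4S,7R,11S,12S,15S)-11,12-epoxy-7-hydroperoxy-4-hydroxycembr-8(19)-en-16,3-olide | C=C1CC[C@@H]2O[C@@]2(C)CC[C@@H]2C[C@@H](OC(=O)[C@H]2C)[C@@](C)(O)CC[C@H]1OO | target

## Step count and risks
Total steps: 8. Longest linear sequence: 7 (steps 1–4 and 6–8; step 5 is a side branch).

**Step 3 (proposed new step).** Risks: Oxone may oxidise the amine or the enamine tautomer, the aldehyde may be over-oxidised, and some intermolecular oxygen transfer to C7=C8 may occur. The sense and level of induction are unknown; one calibration run settles which amine enantiomer delivers 5, and both are equally available. Fallback (known chemistry only), setting out from 4 and rejoining at 12: the epoxide is left out at this stage. Wittig reaction of 4 with 6 gives (2E,6E,10E)-6,10-dimethyl-14-oxopentadeca-2,6,10-trienal F1. The same Mukaiyama–Michael addition with 9 gives the des-epoxy thioester F2. With no epoxide present, the precedented TiCl3/Zn–Cu pinacol macrocyclisation of cembranoid keto-aldehydes can be used, followed by DBU lactonisation, to give the diene macrolide F3. NIS iodoetherification through the 4-OH masks C7=C8 as the iodo-ether F4. Shi epoxidation with the L-fructose-derived ketone (Oxone, K2CO3) then epoxidises the only remaining alkene to the (11S,12S)-epoxy iodo-ether F5. Zn in EtOH/aq. NH4Cl restores the 7E alkene and the 4-OH, giving 12.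

**Step 7.** Risks: the macrocyclic SmI2 pinacol may lose out to simple reduction or dimerisation, and C3/C4 selectivity is uncertain; a samarium-chelated pathway would favour the threo diol, and the relation of C4 to C1 is remote. Fallback, setting out from 10 and rejoining at 12: C3 is set in a separate step instead of in the C–C bond formation. The SmI2 reaction is quenched cold and the open diols are isolated (11 together with the 3-epi-diol F6). Parikh–Doering oxidation of the secondary alcohol gives the macrocyclic hydroxy ketone F7, at which point the C4 epimer is removed by chromatography. Zn(BH4)2 reduction, chelated between 4-OH and C3=O with hydride delivered from the exposed methyl face, gives 11, and DBU then gives 12.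

**Step 8.** Risks: formation of the 8-OOH/Δ6 regioisomer and of the C7 epimer, requiring HPLC separation. Fallback, setting out from 12 and rejoining at 13: the C7 heteroatom is placed by Markovnikov ene-type chlorination (NCS, cat. PhSeCl), which puts chlorine only at C7 and gives the 7-chloro-8(19)-ene allylic chloride F8. Silver-assisted substitution with anhydrous H2O2 (AgOCOCF3, Et2O, 0 °C) then gives 13 and its C7 epimer, which are separated.

## Further compounds
F1 | step 3 | (2E,6E,10E)-6,10-dimethyl-14-oxopentadeca-2,6,10-trienal | CC(=O)CC/C=C(\C)CC/C=C(\C)CC/C=C/C=O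
F2 | step 3 | S-ethyl (2S,3R,6E,10E)-2,6,10-trimethyl-14-oxo-3-(2-oxoethyl)pentadeca-6,10-dienethioate | CC(=O)CC/C=C(\C)CC/C=C(\C)CC[C@H](CC=O)[C@H](C)C(=O)SCC
F3 | step 3 | (1R,3R,4S,7E,11E,15S)-4-hydroxycembra-7,11-dien-16,3-olide | C/C1=C\CC[C@](C)(O)[C@H]2C[C@@H](CC/C(C)=C/CC1)[C@H](C)C(=O)O2
F4 | step 3 | (1R,3R,4S,11E,15S)-4,8-epoxy-7-iodocembr-11-en-16,3-olide (anti adduct, C7/C8 not specified) | CC12CC/C=C(\C)CC[C@@H]3C[C@@H](OC(=O)[C@H]3C)[C@@](C)(O1)CCC2I
F5 | step 3 | (1R,3R,4S,11S,12S,15S)-4,8:11,12-diepoxy-7-iodocembran-16,3-olide (C7/C8 not specified) | CC12CC[C@@H]4O[C@@]4(C)CC[C@@H]3C[C@@H](OC(=O)[C@H]3C)[C@@](C)(O1)CCC2I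
F6 | step 7 | S-ethyl (2S)-2-[(1R,3S,4S,7E,11S,12S)-11,12-epoxy-3,4-dihydroxy-4,8,12-trimethylcyclotetradec-7-en-1-yl]propanethioate | C/C1=C\CC[C@](C)(O)[C@@H](O)C[C@@H](CC[C@]2(C)O[C@H]2CC1)[C@H](C)C(=O)SCC
F7 | step 7 | S-ethyl (2S)-2-[(1R,4S,7E,11S,12S)-11,12-epoxy-4-hydroxy-4,8,12-trimethyl-3-oxocyclotetradec-7-en-1-yl]propanethioate | C/C1=C\CC[C@](C)(O)C(=O)C[C@@H](CC[C@]2(C)O[C@H]2CC1)[C@H](C)C(=O)SCC
F8 | step 8 | (1R,3R,4S,11S,12S,15S)-7-chloro-11,12-epoxy-4-hydroxycembr-8(19)-en-16,3-olide (C7 not specified) | C=C1CC[C@@H]2O[C@@]2(C)CC[C@@H]2C[C@@H](OC(=O)[C@H]2C)[C@@](C)(O)CCC1Cl
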